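All runs are simulated from invented constants.

Hours were the unit I wanted for this flask, since one time at the charge can be held against another.

| flask | substrate | reagent | time |
|---|---|---|---|
| south | 0.120 M | 0.0960 M |  |
| east | 0.120 M | 0.290 M |  |
| south-west | 0.180 M | 0.0960 M |  |
| west | 0.120 M | 0.0960 M | 38 h |

| run | time / h | [target] / M |
|---|---|---|
| south run | 0.76 | 0.0055 |
| south run | 1.4 | 0.0086 |
| south run | 2.8 | 0.0150 |
| south run | 5.2 | 0.0234 |
| south run | 10 | 0.0325 |
| south run | 19 | 0.0427 |
| east run | 0.76 | 0.0360 |
| east run | 1.4 | 0.0548 |
| east run | 2.8 | 0.0775 |
| east run | 5.2 | 0.0952 |
| east run | 10 | 0.1079 |
| east run | 19 | 0.1120 |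
| south-west run | 0.76 | 0.0071 |
| south-west run | 1.4 | 0.0121 |
| south-west run | 2.8 | 0.0209 |
| south-west run | 5.2 | 0.0299 |
| south-west run | 10 | 0.0405 |
| south-west run | 19 | 0.0515 |

(standard deviation of a reading: 4 × 10⁻⁴ M)

1. the exponent of [reagent] in the starting rate at the charge of the south run (at the point where two percent of the substrate have become target)
2. the exponent of [substrate] in the starting rate at the charge of the south run (at the point where two percent of the substrate have become target) (one fixed amount of target, the same in the runs compared)
3. target in the west run at 38 h, as a share of the substrate charged
4. which of these the readings show (the second partner is lost by itself / the substrate is lost by itself / the two partners rest in a complex / two substrates go astray together / nothing beyond the main steps)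

- Overall: substrate + reagent -> target.
- Constant volume, constant temperature.
- "The second partner" is reagent.
- An order is taken over about fifteen percent of the charge, up and down.

I read the rate constant k from each first reading, dividing the mean rate by [substrate] times [reagent] squared at mid-interval, with reagent falling as target forms. The south run gave 7.10 M⁻² h⁻¹; the east run, with 3.02 times the reagent, gave 6.28 M⁻² h⁻¹. The south-west run, with 1.50 times the substrate, gave 6.19 M⁻² h⁻¹. So I committed to order two in reagent, from the south and east runs, and order one in substrate, from the south and south-west runs. The first time is the life of substrate under the main step at the south charge, t_m = 1/(k[reagent] squared) = 17.3 h.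

The second time comes from the east run, whose target at 19 h stood 8.00 mM short of the substrate charged, with 0.178 M of reagent unused. The south-west run, with 1.50 times the substrate, held 1.21 times the target at 19 h, so I chose, without proof, a loss of two substrates together, at rate 2k_d[substrate] squared. Counting the whole gap as loss and integrating over the east run gave 2k_d/k = 0.0665 M, hence t_l = 1/(2k_d[substrate]) = 20.0 h at the south charge. Their ratio t_m/t_l was 0.866: the loss ratio B, substrate lost per target made at that charge, a selectivity factor.

The west flask repeats the south charge. From the south reading at 19 h, I put substrate at 0.0403 M and let it decay with reagent held at 0.0533 M, which gave 44.0 %, on the high side as reagent keeps falling.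

The forecast gave orders 1.95 and 0.97, 44 % and "two substrates go astray together", reasoning “That means substrate is being lost, not reagent”.

The simulation gave orders 2.1 and 1.0, 42.9 % and "two substrates go astray together".

    substrate + 2 reagent → target + reagent (6.768 M⁻² h⁻¹)
    2 substrate → homo dimer (0.2196 M⁻¹ h⁻¹)

Fitted with the two partners resting in a complex, the readings kept a residual of 7.1 scatters. Held at its value for the charge, the loss ratio puts the substrate spent in the west run, with 42.9 % as target, at about 80.1 % of the charge. At the charge of the south-west run the ratio is 1.30, higher than at the south charge, and that run made target equal to a quarter of its substrate charged at 13.0 h.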